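All runs come from a simulation for an exercise; noise was put on by code.

**Dawn run.** The dawn run of this same flask reached 20.9% product at 8.00 h. From 10 mM of starting material and 5 µM of enzyme, that reading is 418 turnovers per enzyme.

| flask | starting material | enzyme | remark |
|---|---|---|---|
| dawn | 10 mM | 5 µM | the very flask that is asked about, followed so far |
| flask | 10 mM | 5.0 µM |  |

- dawn (time / h: product / %, starting material / %): 0.667: 3.1, 97.1; 1.00: 3.3, 98.1; 2.00: 6.6, 93.0; 3.00: 10.8, 89.2; 5.00: 13.8, 84.6; 8.00: 20.9, 80.8

(readings scatter by 1 percentage point)

- the numbers in the tables scatter with a standard deviation of 1 percentage point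
- no earlier run changes the charge of enzyme; that part of a forecast is a guess

1. factor on the rate of making product when 20% of the starting material are converted if enzyme is charged twice over
2. factor on the rate when 20% of the starting material are converted if enzyme is charged at 0.50 µM instead

**Bench rule.** At the bench you would say that rate follows the charge of catalyst, with each enzyme turning at one pace. My own reckoning starts there: 2 for the doubled charge, and 0.100 for 0.50 µM.

**Turnover count.** Now count what the mark, 20% conversion, costs. The turnover bill is the starting material converted at the mark, divided by the enzyme charged. Your flask at 5.0 µM has a bill of 400, about what the dawn reading shows. The flask at 0.50 µM has a bill of 4000, ten times the dawn count. That bill lies past the border of the readings, which stop at 418 turnovers. The dawn run also used one charge of enzyme, so the rule is untested at either new charge. So when you repeat the run, watch the rate per enzyme at 0.50 µM.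

**The forecast.** It gives 2 for the doubled charge and 0.1 for 0.50 µM. Its stated ground is this: “No run varied the enzyme, so its order is assumed”.

**What came.** Doubling gives 1.66, and 0.50 µM gives 0.136. At the mark, the 0.50 µM flask holds 29.7% of its catalyst as complex.

    2 complex ⇌ resting dimer (K = 6.11 × 10⁵ L mol⁻¹, k = 5820 L mol⁻¹ min⁻¹)
    starting material + enzyme ⇌ complex (K = 57.4 L mol⁻¹, k = 64300 L mol⁻¹ min⁻¹)
    complex ⇌ enzyme + product (K = 0.0170 M, k = 4.22 min⁻¹)

Your flask at 5.0 µM reaches the mark at 7.50 h, so its bill of 400 is paid at an average of 53.3 h⁻¹. Its rate at the mark is 0.206 mM h⁻¹, or 41.2 h⁻¹ per enzyme charged. The 0.50 µM flask turns at 55.9 h⁻¹ per enzyme charged at the mark, faster than your flask. Held at that pace, its bill of 4000 would take 71.6 h.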